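Begin with a ratio: 0.700 equiv of reagent per starting material makes reagent the limiting reagent of this flask on paper.

| flask | starting material | reagent | protic impurity | free catalyst | remark |
|---|---|---|---|---|---|
| zeta | 0.40 M | 0.70 equiv | 0.12 M | 21 mol% | run made earlier |
| eta | 0.40 M | 0.70 equiv | 0.12 M | 33 mol% | run made earlier |
| flask | 0.40 M | 0.700 equiv | 0.120 M | 15 mol% |  |

- zeta (time / min: target / %, starting material / %): 1.50: 5, 87; 3.00: 10, 77; 5.00: 19, 62; 6.00: 19, 62; 8.00: 26, 52; 10.0: 38, 44
- eta (time / min: target / %, starting material / %): 0.833: 1, 97; 1.33: 4, 90; 2.00: 8, 85; 4.00: 23, 62; 6.00: 29, 55; 10.0: 44, 35

(readings scatter by 2 percentage points)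

1. apparent order in free catalyst when 50 % of the starting material are converted (percent change of the rate of making target for one percent more free catalyst charged)
2. apparent order in reagent when 50 % of the starting material are converted (percent change of the rate of making target for one percent more reagent charged)
3. factor on the rate of making target when 50 % of the starting material are converted if free catalyst is charged twice over

- steps under discussion: reagent + free catalyst -> catalyst intermediate A; catalyst intermediate B -> free catalyst + target; starting material + catalyst intermediate A -> catalyst intermediate B; starting material + protic impurity -> quenched substrate
- no earlier run changes the charge of reagent; that part of a forecast is a guess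

But not all starting material lost takes reagent with it. Subtract starting material and target from the whole: zeta at 8.00 min leaves a gap of 22.0 %, and eta at 6.00 min leaves 16.0 %. Take their mean, 19.0 %, as a reading of quench, which costs no reagent.

So count what is left, not what is made. At 50 % conversion, let target take the conversion minus the gap, and let the whole catalyst loading of 15 mol% hold reagent. Then 34.3 % of the charge stays free; call that fraction of reagent's own charge the reserve.

Now raise the charge by a small fraction and hold the spending: c_reagent rises by a fraction 2.92 times as large, and that factor is the lever. The order in reagent is therefore this lever times the order in c_reagent itself, which I cannot read here, since no earlier run changes the reagent charge.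

The forecast gave 0.7 in free catalyst, 0.4 in reagent and a factor of 1.5, saying “Reagent order is a guess”.

The flask gives 0.92, 0.35 and 1.83.

    reagent + free catalyst → catalyst intermediate A (k = 7.00 M⁻¹ min⁻¹)
    catalyst intermediate B → free catalyst + target (k = 2.30 min⁻¹)
    starting material + catalyst intermediate A → catalyst intermediate B (k = 0.910 M⁻¹ min⁻¹)
    starting material + protic impurity → quenched substrate (k = 0.380 M⁻¹ min⁻¹)

Divide the flask's order in reagent by its lever: reckoned with this reserve, c_reagent itself carries an order of about 0.120. Take the quench step out of this flask, as a simulated run did, and the apparent order in reagent moves from 0.35 to 1.4.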